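# Proposal: total synthesis of the daucane veratrate 23 by an intramolecular de Mayo ring expansion

Remarks on the chemistry (assumptions):
- Daucane numbering is used throughout: C1 (quaternary, methyl), C2, C3, C4 (carbinol, isopropyl), C5 (ring-fusion CH), C6 (ester carbon), C7, C8 (methyl-bearing alkene carbon), C9, C10.
- The tether between C5 and the alkene carbon C1 must contain three atoms (C4, C3, C2). The acyl group is therefore 4-methylpent-4-enoyl and the acid is 4-methylpent-4-enoic acid 6; one carbon more would close a six-membered ring.
- Hydrazone C=N geometry is left unspecified in the SMILES.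
- From step 7 on, C8 is carried as a mixture of epimers; it becomes sp2 in step 8.
- In step 11 the ligand antipode that gives 19 is used; one comparison of the two commercial mirror images shows which this is.

## The problem

Target 23 is the 3,4-dimethoxybenzoate of a daucane diol: a cyclopentane (C1–C5) trans-fused along C1–C5 to a cycloheptene (C1, C5–C10). Its four contiguous stereocentres are (1R,4R,5S,6S): the C1 methyl and H-5 are trans, the C4 hydroxyl lies on the face of the C1 methyl, and O-6 lies on the face of H-5. C1 is quaternary and unfunctionalised, so it must be fixed in a C–C bond-forming step. Once in place it should direct C4 reliably (attack on a trans-fused C4 ketone anti to the angular methyl), but C5 and C6 only weakly, so C6 needs reagent control and C5 thermodynamic control. The tertiary alcohol dehydrates under acid, the C8=C9 alkene can migrate into conjugation once a C4 carbonyl and a C5=C6 double bond are present, and a C6 acyloxy group beta to a C4 ketone would eliminate; the ester is therefore attached last. Two ketones of similar reactivity, at C4 and C9, appear on the way and must be told apart. The enabling feature is that with ketones at C4 and C9 the path C4–C5–C1–C10–C9 is a 1,5-diketone. This is the retron of a de Mayo reaction: the enol C5=C9 of a 2-acylcyclopentanone (ring C5, C6, C7, C8, C9) adds to an alkene C1=C10 tethered through C4, C3 and C2, which closes ring C1–C5 and expands the cyclopentanone to the seven-membered ring.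

## Retrosynthesis

**Ester C6–O.** Target 23 is cut at the acyl–oxygen bond to diol 21 and veratric acid 22. Only the secondary hydroxyl of 21 can be acylated, so no protecting group is needed, and placing this cut last keeps the base-labile β-acyloxy pattern out of all organometallic steps.

**C4–isopropyl.** Diol 21 is cut at the C4–isopropyl bond to β-hydroxy ketone 20. This is preferred over making the carbinol earlier because only in the saturated, trans-fused ketone does the axial C1 methyl shield one face of C4 clearly. The forward step needs a non-basic isopropyl donor that tolerates a free hydroxyl.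

**C6–O and C5–H.** Ketone 20 is traced through boronate 19 to enone 18 (C6–B and C5–H bonds cut). Conjugate borylation puts the heteroatom on the unhindered β-carbon under catalyst control and leaves C5 as an epimerisable centre that can settle trans-diequatorial to the C6 substituent. A hydroboration of a C4 carbinol alkene was rejected because the isopropyl group would steer boron to the wrong face.

**Enone and C8=C9 alkene.** Enone 18 comes from silyl enol ether 17 (C5=C6 introduced by dehydrogenation). 17 comes from enol triflate 16 (C9–O cut, triflate replaced by hydrogen), and 16 from keto silyl enol ether 14. This order makes the C9 ketone disappear before any nucleophile is used at C4. The silyl enol ether both masks C4 and stores the C4=C5 regiochemistry that later gives the enone without a second enolisation.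

**Telling the ketones apart.** 14 derives from dione 12. The cyclopentanone is the more acidic ketone (about two pKa units for the parent rings) and has the only unhindered methylene (C3), so a slight deficit of base selects it both kinetically and at equilibrium.

**Key disconnection.** Dione 12 is cut at C5–C1 and C9–C10 (with C5–C9 re-formed) to diketone 10, through cyclobutanol 11. Two rings, two skeletal bonds and the quaternary centre arise in one operation, and the product carries carbonyl groups exactly where the target needs the isopropyl carbinol and the alkene. The forward reaction must give the straight adduct and must add to the enol face anti to the C8 methyl.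

**Photosubstrate.** Diketone 10 is cut at the C5–C4 bond to hydrazone 5 and Weinreb amide 7, with enehydrazine 9 as the link. 5 comes from hydrazone 3 by asymmetric methylation, 3 from cyclopentanone 1 and SAMP 2, and 7 from acid 6. The hydrazone serves twice: it sets the C8 methyl centre and it directs the second metalation to the far α-carbon.

## Roads not taken

**Alternative 1: alkylidene carbene C–H insertion.** The cut is the C1–C5 bond of the five-membered ring only. (S)-Citronellol A1 would be degraded to the isopropyl ketone A2; lithiated trimethylsilyldiazomethane would turn the carbonyl into an alkylidene carbene that inserts into the tertiary C–H bond with retention, giving cyclopentene A3.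
- Merits: the quaternary centre comes from the chiral pool with full fidelity and the isopropyl group is already in place. In enantiocontrol this road is better than the chosen plan, which relies on a temporary methyl centre.
- Weak points: A3 contains only the small ring. The seven-membered ring, the C5–C6 bond, the C8=C9 alkene and three stereocentres would all have to be added afterwards. An anti opening of a C4–C5 epoxide would place the new C5 substituent trans to the C4 oxygen, whereas the target has them cis.
- Comparison: the chosen plan sets against the better enantiocontrol the formation of both rings and of the 1,5-dioxygen pattern in a single step.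

**Alternative 2: intramolecular Buchner reaction.** The cut is C1–C5 and C1–C10. Diazoketone A4 would be decomposed by Rh2(OAc)4, or by CuPF6(MeCN)4 with a chiral bisoxazoline; the carbene adds to the ipso and free ortho carbons and the norcaradiene opens to the cycloheptatriene A5.
- Merits: both rings, the quaternary centre and all fifteen skeletal carbons arrive in one step, with the C4 carbinol and a C6 oxygen already present. In convergence this road is better than the chosen plan.
- Weak points: the tertiary benzylic C4 centre of A4 must first be made as a single enantiomer and must then control C1 across the forming ring. An α-methyl diazoketone can lose the carbene by 1,2-hydride shift. A5 needs heavy redox correction: the C2 ketone must be removed next to a quaternary carbon, three ring double bonds reduced to one at C8=C9, and C5 and C6 set by reduction of an enol ether.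
- Comparison: the chosen plan gives in 12 an intermediate whose oxidation pattern maps directly onto the target.

**Alternative 3: Birch reduction and dibromocarbene ring expansion.** The cut inserts C5 between C6 and C1. 2,5-Dimethylanisole A6 would be reduced to diene A7; dibromocarbene (CHBr3, KOt-Bu) adds to the enol ether double bond and the dibromocyclopropane opens, with AgBF4 if needed, to bromodienone A8.
- Merits: cheap aromatic material and no photochemistry. The seven-membered ring with both methyl groups, the C8=C9 alkene, a C6 carbonyl and a C5 handle is reached in three steps. In scalability this road is better.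
- Weak points: A8 is achiral, so all four stereocentres, including the quaternary one, must be created later by conjugate addition to a β,β-disubstituted α-bromo enone and cyclopentannulation. A8 can also lose HBr to a tropone or move its skipped alkene into conjugation.
- Comparison: the chosen plan sets against this the fixing of C1 in the ring-forming step itself.

Key step: step 6

## Route

Step 1
Reactants: 1 cyclopentanone; 2 (S)-1-amino-2-(methoxymethyl)pyrrolidine (SAMP)
Product: 3 (S)-N-cyclopentylidene-2-(methoxymethyl)pyrrolidin-1-amine
Conditions: cyclohexane, 4 Å molecular sieves, 60 °C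
Reagents that add atoms: none
Why: Hydrazone condensation of a ketone with a 1,1-disubstituted hydrazine; water is removed and no stereocentre is formed.

Step 2
Reactants: 3 (S)-N-cyclopentylidene-2-(methoxymethyl)pyrrolidin-1-amine
Product: 5 (2S)-2-(methoxymethyl)-N-[(2R)-2-methylcyclopentylidene]pyrrolidin-1-amine, via lithium azaenolate 4 (not isolated)
Conditions: LiN(i-Pr)2, THF, 0 °C; then MeI, −95 °C → rt; H2O
Reagents that add atoms: iodomethane, CI
Why: SAMP-hydrazone alkylation: the lithium of the azaenolate is chelated by the methoxymethyl group, so iodomethane enters on the face away from the pyrrolidine substituent, which should set the (R) methyl centre.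

Step 3
Reactants: 6 4-methylpent-4-enoic acid
Product: 7 N-methoxy-N,4-dimethylpent-4-enamide
Conditions: MeNHOMe·HCl, EDC·HCl, Et3N, DMAP (cat.), CH2Cl2, 0 °C → rt
Reagents that add atoms: N,O-dimethylhydroxylamine hydrochloride, CNOC.Cl
Why: Carbodiimide amide coupling to the Weinreb amide; the 1,1-disubstituted alkene is inert and no stereocentre is involved.

Step 4
Reactants: 5 (2S)-2-(methoxymethyl)-N-[(2R)-2-methylcyclopentylidene]pyrrolidin-1-amine; 7 N-methoxy-N,4-dimethylpent-4-enamide
Product: 9 1-[(3R)-2-{[(2S)-2-(methoxymethyl)pyrrolidin-1-yl]amino}-3-methylcyclopent-1-en-1-yl]-4-methylpent-4-en-1-one, via lithium azaenolate 8 (not isolated)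
Conditions: LiN(i-Pr)2, THF, 0 °C; then 7, −78 → 0 °C; aq NH4Cl
Reagents that add atoms: none
Why: The second metalation of the hydrazone takes place at the unsubstituted α′-methylene and leaves the methyl centre untouched; acylation by the Weinreb amide (Weinreb ketone synthesis) stops at the chelated tetrahedral adduct, so the acidic product cannot quench azaenolate, and work-up gives the hydrogen-bonded enehydrazine tautomer.

Step 5
Reactants: 9 1-[(3R)-2-{[(2S)-2-(methoxymethyl)pyrrolidin-1-yl]amino}-3-methylcyclopent-1-en-1-yl]-4-methylpent-4-en-1-one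
Product: 10 (5R)-5-methyl-2-(4-methylpent-4-enoyl)cyclopentan-1-one
Conditions: 1 M aq HCl, pentane/Et2O (two-phase), 0 °C → rt
Reagents that add atoms: water, O
Why: Acid hydrolysis of a vinylogous hydrazide; the diketone passes at once into the organic phase, enolisation of the 1,3-dicarbonyl runs toward C5 and not toward the methyl-bearing C8, and the auxiliary is recovered from the aqueous phase.

Step 6
Reactants: 10 (5R)-5-methyl-2-(4-methylpent-4-enoyl)cyclopentan-1-one
Product: 12 (3aR,6R)-3a,6-dimethyloctahydroazulene-1,5-dione, via cyclobutanol photoadduct 11 (not isolated)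
Conditions: hν (medium-pressure Hg lamp, Pyrex, λ > 300 nm), cyclohexane (0.01 M), N2, rt
Reagents that add atoms: none
Why: De Mayo reaction: excitation of the hydrogen-bonded enol of 10 is followed by (2+2) addition of the enol C=C to the tethered 1,1-disubstituted alkene, and cyclobutanol 11, a strained β-hydroxy ketone, opens in the flask by retro-aldol cleavage of C5–C9. The closest known reaction type is the intramolecular de Mayo photocycloaddition of enolised 2-acylcycloalkanones, which gives two-carbon ring-expanded 1,5-diketones. The cyclopentane closes first by 1,5-bonding of C5 to C1 through the three-atom tether (rule of five, straight adduct), the cyclobutane closes by coupling of the C10 radical with C9, and the seven-membered ring is not closed directly but results from fragmentation of the fused cyclopentanol. The only lasting new stereocentre is C1: both five-membered rings must be cis-fused to the cyclobutane, so its configuration follows from the enol face that is attacked, and the C8 methyl next to C9 should send the alkene to the opposite face, which gives (1R). C9 ceases to be a stereocentre on cleavage and C5 becomes epimerisable. The step needs straight rather than crossed regiochemistry, which the tether length secures because closure of C10 on C4 would build a bicyclo[2.1.1]hexane inside the new cyclopentanone, and it needs facial selectivity, which rests on the C8 methyl alone.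

Step 7
Reactants: 12 (3aR,6R)-3a,6-dimethyloctahydroazulene-1,5-dione
Product: 14 (3aR)-1-[(tert-butyldimethylsilyl)oxy]-3a,6-dimethyl-2,3,3a,6,7,8-hexahydroazulen-5(4H)-one, via potassium enolate 13 (not isolated)
Conditions: KN(SiMe3)2 (0.95 equiv), THF, −78 → 0 °C; then TBSCl, −78 °C → rt
Reagents that add atoms: tert-butyldimethylsilyl chloride, CC(C)(C)[Si](C)(C)Cl
Why: Thermodynamic enolate formation and O-silylation: the cyclopentanone is the more acidic ketone and its C3 methylene the only unhindered α-site, so a slight deficit of base settles on this ketone and proton exchange moves the enolate to the more substituted C4=C5 position, where TBSCl traps it; any epimerisation at C8 is harmless.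

Step 8
Reactants: 14 (3aR)-1-[(tert-butyldimethylsilyl)oxy]-3a,6-dimethyl-2,3,3a,6,7,8-hexahydroazulen-5(4H)-one
Product: 16 (3aR)-1-[(tert-butyldimethylsilyl)oxy]-3a,6-dimethyl-2,3,3a,4,7,8-hexahydroazulen-5-yl trifluoromethanesulfonate, via lithium enolate 15 (not isolated)
Conditions: LiN(SiMe3)2 (0.95 equiv), THF, −78 °C → rt; then PhNTf2, 0 °C → rt; aq NH4Cl
Reagents that add atoms: N-phenylbis(trifluoromethanesulfonimide), O=S(=O)(N(c1ccccc1)S(=O)(=O)C(F)(F)F)C(F)(F)F
Why: Enol triflate formation from the thermodynamic lithium enolate: the C10 methylene is shielded by the adjacent quaternary C1 and equilibration favours the tetrasubstituted C8=C9 enolate, while the silyl enol ether keeps C4 out of play.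

Step 9
Reactants: 16 (3aR)-1-[(tert-butyldimethylsilyl)oxy]-3a,6-dimethyl-2,3,3a,4,7,8-hexahydroazulen-5-yl trifluoromethanesulfonate
Product: 17 tert-butyl{[(3aR)-3a,6-dimethyl-2,3,3a,4,7,8-hexahydroazulen-1-yl]oxy}dimethylsilane
Conditions: Pd(PPh3)4 (5 mol %), HCO2H, Et3N (excess), DMF, 60 °C
Reagents that add atoms: none
Why: Palladium-catalysed formate reduction of an enol triflate (oxidative addition, formate exchange, decarboxylation, reductive elimination) places hydrogen on C9 and leaves the C8=C9 alkene where the triflate defined it; a zerovalent palladium source and excess amine spare the silyl enol ether.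

Step 10
Reactants: 17 tert-butyl{[(3aR)-3a,6-dimethyl-2,3,3a,4,7,8-hexahydroazulen-1-yl]oxy}dimethylsilane
Product: 18 (3aR)-3a,6-dimethyl-3,3a,4,7-tetrahydroazulen-1(2H)-one
Conditions: Pd(OAc)2 (1.1 equiv), MeCN, rt → 40 °C
Reagents that add atoms: none
Why: Saegusa–Ito oxidation: the divalent palladium enolate at C5 has β-hydrogens only at C6 because C1 is quaternary, so the C5=C6 enone forms regiospecifically and the isolated trisubstituted alkene is left alone.

Step 11
Reactants: 18 (3aR)-3a,6-dimethyl-3,3a,4,7-tetrahydroazulen-1(2H)-one
Product: 19 (3aR,8S,8aR)-3a,6-dimethyl-8-(4,4,5,5-tetramethyl-1,3,2-dioxaborolan-2-yl)-3,3a,4,7,8,8a-hexahydroazulen-1(2H)-one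
Conditions: B2pin2, CuCl (5 mol %), NaOt-Bu (10 mol %), 1-[2-(diphenylphosphino)ferrocenyl]ethyldicyclohexylphosphine (6 mol %; the Josiphos antipode that furnishes 19), MeOH (2 equiv), THF, rt
Reagents that add atoms: bis(pinacolato)diboron, CC1(C)OB(OC1(C)C)B1OC(C)(C)C(C)(C)O1
Why: Copper-catalysed conjugate borylation: the monovalent copper boryl complex delivers boron to the unhindered β-carbon C6, and because the bias from C1 is small the chiral bisphosphine is relied on to choose the face anti to the C1 methyl; methanol protonates the enolate, and the still epimerisable C5 should settle with C4 and the bulky boryl group trans-diequatorial on the seven-membered ring, which is the trans ring fusion.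

Step 12
Reactants: 19 (3aR,8S,8aR)-3a,6-dimethyl-8-(4,4,5,5-tetramethyl-1,3,2-dioxaborolan-2-yl)-3,3a,4,7,8,8a-hexahydroazulen-1(2H)-one
Product: 20 (3aR,8S,8aS)-8-hydroxy-3a,6-dimethyl-3,3a,4,7,8,8a-hexahydroazulen-1(2H)-one
Conditions: NaBO3·4H2O, THF/H2O, rt
Reagents that add atoms: sodium perborate tetrahydrate, [Na+].[Na+].O[B-]1(O)OO[B-](O)(O)OO1
Why: Oxidation of the C–B bond with retention gives the C6 alcohol of the configuration set in step 11; perborate does not touch the trisubstituted alkene and is mild enough for a β-hydroxy ketone.

Step 13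
Reactants: 20 (3aR,8S,8aS)-8-hydroxy-3a,6-dimethyl-3,3a,4,7,8,8a-hexahydroazulen-1(2H)-one
Product: 21 (3R,3aS,4S,8aR)-6,8a-dimethyl-3-(propan-2-yl)-1,2,3,3a,4,5,8,8a-octahydroazulene-3,4-diol
Conditions: i-PrMgCl (4 equiv), CeCl3 (4 equiv), THF, −78 → 0 °C; aq NH4Cl
Reagents that add atoms: isopropylmagnesium chloride, CC(C)[Mg]Cl
Why: Organocerium addition to a ketone: the first equivalent forms the C6 alkoxide, which cannot be eliminated and holds the metal on the H-5 face, and the isopropyl group should add to C4 anti to the axial C1 methyl of the trans-fused ketone, giving the (4R) carbinol; the trivalent cerium reagent suppresses enolisation and β-hydride reduction.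

Step 14
Reactants: 21 (3R,3aS,4S,8aR)-6,8a-dimethyl-3-(propan-2-yl)-1,2,3,3a,4,5,8,8a-octahydroazulene-3,4-diol; 22 3,4-dimethoxybenzoic acid (veratric acid)
Product: 23 (3R,3aS,4S,8aR)-3-hydroxy-6,8a-dimethyl-3-(propan-2-yl)-1,2,3,3a,4,5,8,8a-octahydroazulen-4-yl 3,4-dimethoxybenzoate
Conditions: DCC, DMAP, toluene, 70 °C
Reagents that add atoms: none
Why: Steglich esterification: only the secondary C6 hydroxyl is acylated, the tertiary C4 hydroxyl being inert under these conditions, and no stereocentre is touched.

## Compound list

1 | cyclopentanone | O=C1CCCC1 | starting material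
2 | (S)-1-amino-2-(methoxymethyl)pyrrolidine (SAMP) | COC[C@@H]1CCCN1N | starting material
3 | (S)-N-cyclopentylidene-2-(methoxymethyl)pyrrolidin-1-amine | COC[C@@H]1CCCN1N=C1CCCC1 | intermediate
4 | lithium azaenolate of 3 (N-lithio enehydrazide) | COC[C@@H]1CCCN1N([Li])C1=CCCC1 | intermediate (not isolated)
5 | (2S)-2-(methoxymethyl)-N-[(2R)-2-methylcyclopentylidene]pyrrolidin-1-amine | COC[C@@H]1CCCN1N=C1CCC[C@H]1C | intermediate
6 | 4-methylpent-4-enoic acid | C=C(C)CCC(=O)O | starting material
7 | N-methoxy-N,4-dimethylpent-4-enamide | C=C(C)CCC(=O)N(C)OC | intermediate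
8 | lithium azaenolate of 5 (metalated at the unsubstituted α′-carbon) | COC[C@@H]1CCCN1N([Li])C1=CCC[C@H]1C | intermediate (not isolated)
9 | 1-[(3R)-2-{[(2S)-2-(methoxymethyl)pyrrolidin-1-yl]amino}-3-methylcyclopent-1-en-1-yl]-4-methylpent-4-en-1-one | COC[C@@H]1CCCN1NC1=C(C(=O)CCC(C)=C)CC[C@H]1C | intermediate
10 | (5R)-5-methyl-2-(4-methylpent-4-enoyl)cyclopentan-1-one (reacts as its enol; C2 not a fixed stereocentre) | C[C@@H]1CCC(C(=O)CCC(C)=C)C1=O | intermediate
11 | (1R,5R,7R,8R)-7-hydroxy-5,8-dimethyltricyclo[5.3.0.0^{1,5}]decan-2-one (cyclobutanol photoadduct) | C[C@@H]1CC[C@@]23C(=O)CC[C@]2(C)C[C@@]13O | intermediate (not isolated)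
12 | (3aR,6R)-3a,6-dimethyloctahydroazulene-1,5-dione (C8a, daucane C5, epimerisable) | C[C@@H]1CCC2C(=O)CC[C@]2(C)CC1=O | intermediate
13 | potassium enolate of 12 at daucane C4=C5 | CC1CCC2=C(O[K])CC[C@]2(C)CC1=O | intermediate (not isolated)
14 | (3aR)-1-[(tert-butyldimethylsilyl)oxy]-3a,6-dimethyl-2,3,3a,6,7,8-hexahydroazulen-5(4H)-one (C6 epimers) | CC1CCC2=C(O[Si](C)(C)C(C)(C)C)CC[C@]2(C)CC1=O | intermediate
15 | lithium enolate of 14 at daucane C8=C9 | CC1=C(O[Li])C[C@@]2(C)CCC(O[Si](C)(C)C(C)(C)C)=C2CC1 | intermediate (not isolated)
16 | (3aR)-1-[(tert-butyldimethylsilyl)oxy]-3a,6-dimethyl-2,3,3a,4,7,8-hexahydroazulen-5-yl trifluoromethanesulfonate | CC1=C(OS(=O)(=O)C(F)(F)F)C[C@@]2(C)CCC(O[Si](C)(C)C(C)(C)C)=C2CC1 | intermediate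
17 | tert-butyl{[(3aR)-3a,6-dimethyl-2,3,3a,4,7,8-hexahydroazulen-1-yl]oxy}dimethylsilane | CC1=CC[C@@]2(C)CCC(O[Si](C)(C)C(C)(C)C)=C2CC1 | intermediate
18 | (3aR)-3a,6-dimethyl-3,3a,4,7-tetrahydroazulen-1(2H)-one | O=C1CC[C@]2(C)CC=C(C)CC=C12 | intermediate
19 | (3aR,8S,8aR)-3a,6-dimethyl-8-(4,4,5,5-tetramethyl-1,3,2-dioxaborolan-2-yl)-3,3a,4,7,8,8a-hexahydroazulen-1(2H)-one | CC1(C)OB(OC1(C)C)[C@H]1CC(C)=CC[C@@]2(C)CCC(=O)[C@H]12 | intermediate
20 | (3aR,8S,8aS)-8-hydroxy-3a,6-dimethyl-3,3a,4,7,8,8a-hexahydroazulen-1(2H)-one | O[C@H]1CC(C)=CC[C@@]2(C)CCC(=O)[C@H]12 | intermediate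
21 | (3R,3aS,4S,8aR)-6,8a-dimethyl-3-(propan-2-yl)-1,2,3,3a,4,5,8,8a-octahydroazulene-3,4-diol | O[C@H]1CC(C)=CC[C@@]2(C)CC[C@@](O)(C(C)C)[C@H]12 | intermediate
22 | 3,4-dimethoxybenzoic acid (veratric acid) | COc1ccc(C(=O)O)cc1OC | starting material
23 | (3R,3aS,4S,8aR)-3-hydroxy-6,8a-dimethyl-3-(propan-2-yl)-1,2,3,3a,4,5,8,8a-octahydroazulen-4-yl 3,4-dimethoxybenzoate | COc1ccc(C(=O)O[C@H]2CC(C)=CC[C@@]3(C)CC[C@@](O)(C(C)C)[C@H]23)cc1OC | target

## Step count and least certain steps

Total: 14 steps. Longest linear sequence: 13 steps (steps 1, 2 and 4–14, from cyclopentanone); step 3 is a one-step side branch.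

**Step 6 (key step).**
- What may go wrong: incomplete facial discrimination by the single C8 methyl. Because C8 is later made sp2, any addition on the wrong face ends as loss of enantiomeric purity at C1. Crossed closure, or addition through the exocyclic enol tautomer that 2-acylcyclopentanones prefer, would divert material, and slow epimerisation of C8 in the diketone would add to the loss.
- Fallback, from 10: O-acylation with benzyl chloroformate and pyridine gives benzyl [(5R)-5-methyl-2-(4-methylpent-4-enoyl)cyclopent-1-en-1-yl] carbonate F1. This fixes the ring enol, removes the 1,3-dicarbonyl acidity and pushes the C8 methyl out of the plane of the neighbouring carbonate.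
- Irradiation through Pyrex then gives benzyl (1R,5R,7R,8R)-5,8-dimethyl-2-oxotricyclo[5.3.0.0^{1,5}]decan-7-yl carbonate F2. This is a stable cyclobutane in which C8 can no longer epimerise and from which the facial isomer can be separated.
- Hydrogenolysis (H2, Pd/C, EtOAc) frees cyclobutanol 11, which fragments to 12, where the route is rejoined.

**Step 11.**
- What may go wrong: mismatch between catalyst and substrate giving poor facial selectivity at C6; slow borylcupration of the α-branched enone; alkoxide-induced migration of the C8=C9 double bond into conjugation through the doubly allylic C7; protonation at C5 that leaves the cis-fused ketone.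
- Fallback, from 18: nucleophilic epoxidation with lithium tert-butyl peroxide (t-BuOOH in excess over n-BuLi, THF, −78 → −20 °C; the only base present is the weakly basic peroxide anion) gives (3aR,8S,8aR)-8,8a-epoxy-3a,6-dimethyl-3,3a,4,7,8,8a-hexahydroazulen-1(2H)-one F9, to be separated from its facial isomer.
- SmI2 in THF/MeOH at −90 °C opens the epoxide at C5, and the samarium-bound C6 alkoxide should guide protonation of C5 to its own face, giving 20, where the route is rejoined.

**Step 7.**
- What may go wrong: incomplete site selection. Proton exchange may stop at the kinetic C3 enolate or spread to the C9 ketone, giving regioisomeric silyl enol ethers; aldol self-reaction of the dione under equilibrating base is a further risk.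
- Fallback, from 12, kinetic differentiation: LiN(i-Pr)2 (1.05 equiv, THF, −78 °C) removes a proton from the unhindered C3 methylene and TBSCl/DMPU gives (3aR)-1-[(tert-butyldimethylsilyl)oxy]-3a,6-dimethyl-3,3a,6,7,8,8a-hexahydroazulen-5(4H)-one F3.
- The conditions of steps 8 and 9 then give (3aR)-1-[(tert-butyldimethylsilyl)oxy]-3a,6-dimethyl-3,3a,4,7,8,8a-hexahydroazulen-5-yl trifluoromethanesulfonate F4 and tert-butyl{[(3aS)-3a,6-dimethyl-3,3a,4,7,8,8a-hexahydroazulen-1-yl]oxy}dimethylsilane F5.
- Bu4NF/AcOH releases (3aR)-3a,6-dimethyl-3,3a,4,7,8,8a-hexahydroazulen-1(2H)-one F6, now the only ketone. TMSOTf/Et3N gives the more substituted {[(3aR)-3a,6-dimethyl-2,3,3a,4,7,8-hexahydroazulen-1-yl]oxy}trimethylsilane F7, and Saegusa–Ito oxidation gives 18, where the route is rejoined.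

**Step 8.**
- What may go wrong: enolisation toward C10 instead of C8, which would place the triflate, and later the alkene, at C9=C10.
- Fallback, from 14: TMSCl, NaI and Et3N in MeCN give under equilibrating conditions (3aR)-1-[(tert-butyldimethylsilyl)oxy]-3a,6-dimethyl-5-[(trimethylsilyl)oxy]-2,3,3a,4,7,8-hexahydroazulene F8, which can be freed from its regioisomer. MeLi cleaves only the trimethylsilyl ether and regenerates enolate 15 regiospecifically; PhNTf2 then gives 16, where the route is rejoined.

**Step 13.**
- What may go wrong: enolisation or β-hydride reduction of the hindered ketone instead of addition, and loss of facial control if C5 has not reached the trans fusion.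
- Fallback, from 20: isopropenylmagnesium bromide with CeCl3, a smaller donor without β-hydrogens on sp3 carbon, gives (3S,3aS,4S,8aR)-6,8a-dimethyl-3-(prop-1-en-2-yl)-1,2,3,3a,4,5,8,8a-octahydroazulene-3,4-diol F10. Hydrogenation with RhCl(PPh3)3 reduces only the 1,1-disubstituted alkene and gives 21, where the route is rejoined.

## Further compounds

F1 | step 6 | benzyl [(5R)-5-methyl-2-(4-methylpent-4-enoyl)cyclopent-1-en-1-yl] carbonate | C[C@@H]1CCC(C(=O)CCC(C)=C)=C1OC(=O)OCc1ccccc1
F2 | step 6 | benzyl (1R,5R,7R,8R)-5,8-dimethyl-2-oxotricyclo[5.3.0.0^{1,5}]decan-7-yl carbonate | C[C@@H]1CC[C@@]23C(=O)CC[C@]2(C)C[C@@]13OC(=O)OCc1ccccc1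
F3 | step 7 | (3aR)-1-[(tert-butyldimethylsilyl)oxy]-3a,6-dimethyl-3,3a,6,7,8,8a-hexahydroazulen-5(4H)-one | CC1CCC2C(O[Si](C)(C)C(C)(C)C)=CC[C@]2(C)CC1=O
F4 | step 7 | (3aR)-1-[(tert-butyldimethylsilyl)oxy]-3a,6-dimethyl-3,3a,4,7,8,8a-hexahydroazulen-5-yl trifluoromethanesulfonate | CC1=C(OS(=O)(=O)C(F)(F)F)C[C@@]2(C)CC=C(O[Si](C)(C)C(C)(C)C)C2CC1
F5 | step 7 | tert-butyl{[(3aS)-3a,6-dimethyl-3,3a,4,7,8,8a-hexahydroazulen-1-yl]oxy}dimethylsilane | CC1=CC[C@@]2(C)CC=C(O[Si](C)(C)C(C)(C)C)C2CC1
F6 | step 7 | (3aR)-3a,6-dimethyl-3,3a,4,7,8,8a-hexahydroazulen-1(2H)-one | CC1=CC[C@@]2(C)CCC(=O)C2CC1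
F7 | step 7 | {[(3aR)-3a,6-dimethyl-2,3,3a,4,7,8-hexahydroazulen-1-yl]oxy}trimethylsilane | CC1=CC[C@@]2(C)CCC(O[Si](C)(C)C)=C2CC1
F8 | step 8 | (3aR)-1-[(tert-butyldimethylsilyl)oxy]-3a,6-dimethyl-5-[(trimethylsilyl)oxy]-2,3,3a,4,7,8-hexahydroazulene | CC1=C(O[Si](C)(C)C)C[C@@]2(C)CCC(O[Si](C)(C)C(C)(C)C)=C2CC1
F9 | step 11 | (3aR,8S,8aR)-8,8a-epoxy-3a,6-dimethyl-3,3a,4,7,8,8a-hexahydroazulen-1(2H)-one | O1[C@H]2CC(C)=CC[C@@]3(C)CCC(=O)[C@]123
F10 | step 13 | (3S,3aS,4S,8aR)-6,8a-dimethyl-3-(prop-1-en-2-yl)-1,2,3,3a,4,5,8,8a-octahydroazulene-3,4-diol | O[C@H]1CC(C)=CC[C@@]2(C)CC[C@@](O)(C(C)=C)[C@H]12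
A1 | alternative 1 | (S)-citronellol, (3S)-3,7-dimethyloct-6-en-1-ol | C[C@@H](CCC=C(C)C)CCO
A2 | alternative 1 | (6S)-8-[(tert-butyldimethylsilyl)oxy]-2,6-dimethyloctan-3-one | CC(C)C(=O)CC[C@H](C)CCO[Si](C)(C)C(C)(C)C
A3 | alternative 1 | tert-butyl{2-[(1R)-1-methyl-3-(propan-2-yl)cyclopent-2-en-1-yl]ethoxy}dimethylsilane | CC(C)C1=C[C@@](C)(CCO[Si](C)(C)C(C)(C)C)CC1
A4 | alternative 2 | (5R)-2-diazo-5-(2-methoxy-4-methylphenyl)-6-methyl-5-[(trimethylsilyl)oxy]heptan-3-one | COc1cc(C)ccc1[C@](O[Si](C)(C)C)(C(C)C)CC(=O)C(C)=[N+]=[N-]
A5 | alternative 2 | 8-methoxy-3a,6-dimethyl-1-(propan-2-yl)-1-[(trimethylsilyl)oxy]-1,2-dihydroazulen-3(3aH)-one | COC1=C2[C@](O[Si](C)(C)C)(C(C)C)CC(=O)[C@]2(C)C=CC(C)=C1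
A6 | alternative 3 | 2,5-dimethylanisole | COc1cc(C)ccc1C
A7 | alternative 3 | 1-methoxy-2,5-dimethylcyclohexa-1,4-diene | COC1=C(C)CC=C(C)C1
A8 | alternative 3 | 2-bromo-3,6-dimethylcyclohepta-2,5-dien-1-one | CC1=CCC(C)=C(Br)C(=O)C1
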